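## The problem

The target is a flavonol: a 4H-chromen-4-one in which ring A and ring C share C4a–C8a, with a 4-hydroxy-3-methoxyphenyl ring B on C2. It has no stereocentre, so nothing can be relayed. The only stereochemical element that arises on the way is the geometry of an acyclic precursor of the C2=C3 bond. The real difficulty is constitutional. Six oxygens at C3, C5, C7, C8, C3′ and C4′ must end as OH, OH, O-prenyl, OMe, OMe and OH, so the 7-oxygen has to be told apart from three other hydroxyls of similar acidity. Ring A is hexasubstituted, with a single hydrogen at C6, so its oxygen pattern must be bought or set early and cannot be corrected by late electrophilic substitution. The prenyl aryl ether is the fragile group: it does not survive hydrogenolysis, strong Brønsted or Lewis acids (ionisation, 1,3-shift), prolonged heating (Claisen rearrangement to C6) or alkyllithiums (allylic α-oxy protons). The 3-hydroxy-4-pyranone is also opened by strong nucleophiles. The feature that makes the key step possible is that the C4 carbonyl lies between two carbons that oxygen makes acidic: C4a, the ring-A carbon flanked by O1 and the 5-oxygen, and C3, an enol-ether carbon carrying the 3-oxygen. C4 can therefore be inserted last, as a one-carbon dielectrophile between two carbanions.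

## Retrosynthesis

**20 ⇒ 19 ⇒ 18 ⇒ 17 (three O–CH2 acetal bonds, the O7–prenyl bond, the O7–Si bond).** The prenyl group cannot pass an organolithium step, so it is attached after ring C exists. The 7-oxygen must then be uniquely addressable, which a bulky silyl ether provides. The other three hydroxyls carry methoxymethyl (MOM) groups, which are the best ortho-directing and chelating acetals and fall together under mild acid. The neighbouring option, prenylating the unprotected tetraol, would have to discriminate the 7-OH from the 4′- and 3-OH. These cuts do not simplify the skeleton; they set up an orthogonal Si/acetal pair. The forward steps are fluoride desilylation, a Williamson etherification and a mild acetal cleavage.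

**17 ⇒ 13 + 14 (C4–C4a and C3–C4).** The classical cuts at O1–C2 (diketone cyclodehydration) or C2–C3 (chalcone oxidation) need a preformed 2-hydroxyaryl ketone. That means a Friedel–Crafts or Fries acylation on a ring carrying acid-labile groups, and the oxidative chalcone closure is diverted to aurones by a 6′-substituent. Cutting both bonds to C4 removes ring C and the carbonyl at once. What remains is the acyclic aryl enol ether 13 and the one-carbon reagent 14. The forward reaction needs two site-selective metalations (C4a, then C3) and an enol ether in which C3–H is cis to O1, that is, the E isomer.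

**13 ⇒ 10 + 12 (C2–C1′).** The geometry of 13 is the weak point of any route through it. The obvious neighbouring cut at O3–CH2 (O-alkylation of the enolate of an α-aryloxy arylacetaldehyde) leaves the geometry to an enolate in which the two oxygens prefer to be cis, which leads to the wrong isomer. Cutting the bond to ring B turns this preference into an asset. In the ketene acetal phosphate 10 the phosphate sits cis to the MOM-oxy group, and a stereoretentive cross-coupling with the boronate 12 puts ring B in that place. The aryloxy group is then trans to MOM-oxy, as required. The precursors are an ester-derived enol phosphate and a simple arylboronate. The forward reaction must couple with retention and without hydrolysing the ketene acetal.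

**10 ⇒ 9 (O–P bond, enolisation).** The phosphate comes from the aryl ester 9 by O-phosphorylation of its enolate. α-Alkoxy ester enolates place the α-oxygen cis to the enolate oxygen, by chelation and by the open-transition-state preference alike. The ester enolate must be trapped before it loses aryloxide.

**9 ⇒ 8 ⇒ 6 ⇒ 2 + 5; 2 ⇒ 1; 5 ⇒ 4 ⇒ 3 (O5–CH2, C5–O, the ester C–O, O7–Si).** The 5-oxygen is introduced by C–H borylation and oxidation of 6 through the boronate 7. In a 1,2,3-trisubstituted benzene this reaction goes to the only position without an ortho neighbour. The alternative, degrading a benzoate carbon to oxygen on a gallate-type ring, needs a redox sequence and a temporary third protecting group. The ester of 6 serves as the protecting group of O1 during this operation and later becomes C2 and C3. Compound 2 comes from the symmetric diol 1 by monosilylation, and acid 5 from methyl glycolate 3 through 4.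

**12 ⇒ 11 (O–CH2).** Ring B is bought as the phenol boronate 11 and needs only MOM protection.

## Roads not taken

**Alternative 1: methoxyfuran Diels–Alder and bridge opening to ring A.**
- **Cut and key step:** C5–C6 and C7–C8 of ring A. A fully substituted 2-methoxyfuran adds to an acetylenic methyl ketone, and the oxanorbornadiene opens at its acetal carbon to the phenol A1, methyl 4-acetyl-6-hydroxy-3-methoxy-2-(pivaloyloxy)benzoate.
- **Merits:** The cycloaddition writes the whole substitution pattern of ring A in one step. It delivers the three oxygens already differentiated (free OH for the later 5-OH, pivalate for O1, OMe for C8), and the C4 carbon is already attached.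
- **Weak points:** The acetyl group is only a latent 7-oxygen and needs a Baeyer–Villiger oxidation and hydrolysis. The furan is itself a multistep, acid-sensitive intermediate. Ring C and ring B are untouched, so from A1 a classical acylation and cyclodehydration sequence must still be run.
- **Comparison:** It is better in one respect: it needs no statistical desymmetrisation, which the chosen plan accepts in step 1. Against that, the chosen plan buys ring A, installs the missing oxygen in one operation and closes ring C in the key step.

**Alternative 2: quinoid acylketene and enamine cycloaddition to ring C.**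
- **Cut and key step:** C3–C4 and O1–C2. Irradiation of a ring-A benzodioxinone releases a quinoid acylketene. An enamine of the ring-B α-MOM-oxy ketone attacks it through its β-carbon, the oxygen closes onto the α-carbon and the amine is lost. The product A2 is 8-methoxy-3,5-bis(methoxymethoxy)-2-[3-methoxy-4-(methoxymethoxy)phenyl]-7-[(3-methylbut-2-en-1-yl)oxy]-4H-chromen-4-one, the same substance as compound 19 of the route.
- **Merits:** These are real advantages. The step is convergent and neutral, it tolerates the prenyl ether so A2 is one step from the target where the chosen plan needs three after its key step, and it has no alkene-geometry requirement.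
- **Weak points:** The benzodioxinone presupposes the hexasubstituted salicylic acid, so the C4–C4a bond must be made separately anyway. Acetonide formation on a 6-alkoxysalicylic acid normally uses strongly acidic anhydride conditions that MOM and prenyl ethers would not survive. Trapping of photogenerated quinoid ketenes by enamines to give chromones is not established. The secondary amine expelled in each productive event is an excellent ketene trap, so it diverts the ketene to a salicylamide. The enamine of an α-alkoxy aryl ketone is hard to form and easily hydrolysed.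
- **Comparison:** The chosen plan pays with strongly basic conditions and a longer end-game. It gains a trivial C1 reagent, needs no salicylate or dioxinone, and relies on well-understood directing effects for the first metalation.

**Alternative 3: biomimetic Claisen–Dieckmann fold of a masked polyketide chain.**
- **Cut and key step:** C6–C7 and C8–C8a of ring A. A γ-lithiated enol-ether malonate is C-acylated by a methoxyacetate ester, and Mg(OMe)2 drives Dieckmann closure to A3, methyl 6-(benzyloxy)-2,4-dihydroxy-3-methoxybenzoate.
- **Merits:** The inputs are cheap and acyclic, the 8-methoxy group comes with the acylating ester, and the C4 carbon is in place. The later 7-hydroxyl is free while the later O1 hydroxyl is hydrogen-bonded to the ester, so selective 7-O-prenylation should be possible without a statistical step. In this respect it is better than the chosen plan.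
- **Weak points:** It builds an arene whose oxygen pattern is commercially accessible. The 5-O-benzyl group must later be removed in the presence of the prenyl ether, which excludes hydrogenolysis and leaves Lewis acids that threaten the prenyl group. Ring C and ring B still require a separate classical sequence.
- **Comparison:** The chosen plan sets against it a ring A that is bought and not built, protecting groups that all leave without reduction or Lewis acid, and a key step that forms ring C.

Key step: step 10

Remark: the target has no stereocentre; the only stereochemical requirement of the route is that enol ether 13 be the E isomer (MOM-oxy group trans to the aryloxy group).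

## Route

Step 1
Reactants: 1 2-methoxybenzene-1,3-diol
Product: 2 2-methoxy-3-[(triisopropylsilyl)oxy]phenol
Conditions: i-Pr3SiCl (1.0 equiv), imidazole, DMF, 0 °C → rt; diol and bis-silyl ether separated and recycled
Reagents that add atoms: chlorotriisopropylsilane, CC(C)[Si](Cl)(C(C)C)C(C)C
Why: Silyl ether formation on a phenol; the two hydroxyls of 1 are equivalent, so one equivalent of the bulky chlorosilane should give mainly the mono-ether by statistical desymmetrisation.

Step 2
Reactants: 3 methyl hydroxyacetate (methyl glycolate)
Product: 4 methyl (methoxymethoxy)acetate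
Conditions: MeOCH2Cl, i-Pr2NEt, CH2Cl2, 0 °C → rt
Reagents that add atoms: chloromethyl methyl ether, COCCl
Why: MOM protection (O-alkylation) of a primary alcohol with an amine base; the methyl ester is inert.

Step 3
Reactants: 4 methyl (methoxymethoxy)acetate
Product: 5 (methoxymethoxy)acetic acid
Conditions: LiOH, THF–H2O, 0 °C → rt; then dilute HCl to pH 3 at 0 °C
Reagents that add atoms: water (as aqueous LiOH), O
Why: Ester saponification; the MOM acetal is stable to base and should survive a brief, cold acidification to pH 3.

Step 4
Reactants: 2 2-methoxy-3-[(triisopropylsilyl)oxy]phenol; 5 (methoxymethoxy)acetic acid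
Product: 6 2-methoxy-3-[(triisopropylsilyl)oxy]phenyl (methoxymethoxy)acetate
Conditions: EDC·HCl, 4-(dimethylamino)pyridine (cat.), CH2Cl2, 0 °C → rt
Reagents that add atoms: none
Why: Steglich esterification acylates the OMe-flanked phenol under neutral conditions that keep the MOM acetal and the silyl ether.

Step 5
Reactants: 6 2-methoxy-3-[(triisopropylsilyl)oxy]phenyl (methoxymethoxy)acetate
Product: 8 5-hydroxy-2-methoxy-3-[(triisopropylsilyl)oxy]phenyl (methoxymethoxy)acetate, via arylboronate 7 (not isolated)
Conditions: [Ir(OMe)(cod)]2 (1.5 mol %; cod = cycloocta-1,5-diene), 4,4′-di-tert-butyl-2,2′-bipyridine (3 mol %), B2pin2, THF, 65 °C; concentrate; KHSO5 (as 2KHSO5·KHSO4·K2SO4), acetone–H2O, 0 °C → rt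
Reagents that add atoms: bis(pinacolato)diboron, CC1(C)OB(OC1(C)C)B1OC(C)(C)C(C)(C)O1 (boron of 7); potassium peroxymonosulfate, [K+].OOS(=O)(=O)[O-] (phenolic oxygen of 8)
Why: Iridium-catalysed C–H borylation is sterically controlled and in a 1,2,3-trisubstituted benzene should go to C5, the only position without an ortho substituent. Oxidation of the boronate with peroxymonosulfate is fast and non-basic, so the aryl ester and the silyl ether should remain.

Step 6
Reactants: 8 5-hydroxy-2-methoxy-3-[(triisopropylsilyl)oxy]phenyl (methoxymethoxy)acetate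
Product: 9 2-methoxy-5-(methoxymethoxy)-3-[(triisopropylsilyl)oxy]phenyl (methoxymethoxy)acetate
Conditions: MeOCH2Cl, i-Pr2NEt, CH2Cl2, 0 °C → rt
Reagents that add atoms: chloromethyl methyl ether, COCCl
Why: MOM protection of a phenol; the amine base is too weak to cleave or transfer the aryl ester.

Step 7
Reactants: 9 2-methoxy-5-(methoxymethoxy)-3-[(triisopropylsilyl)oxy]phenyl (methoxymethoxy)acetate
Product: 10 (Z)-1-{2-methoxy-5-(methoxymethoxy)-3-[(triisopropylsilyl)oxy]phenoxy}-2-(methoxymethoxy)ethenyl diphenyl phosphate
Conditions: (PhO)2P(O)Cl, then KN(SiMe3)2 added last, THF–DMPU, −78 °C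
Reagents that add atoms: diphenyl chlorophosphate, O=P(Cl)(Oc1ccccc1)Oc1ccccc1
Why: O-phosphorylation of an ester enolate to a ketene acetal phosphate, with the base added to ester plus chlorophosphate so that the enolate is trapped before it can lose aryloxide. α-Alkoxy ester enolates form with the α-oxygen cis to the enolate oxygen (chelation and the open-transition-state preference agree), which puts the phosphate cis and the aryloxy group trans to the MOM-oxy group.

Step 8
Reactants: 11 2-methoxy-4-(4,4,5,5-tetramethyl-1,3,2-dioxaborolan-2-yl)phenol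
Product: 12 2-[3-methoxy-4-(methoxymethoxy)phenyl]-4,4,5,5-tetramethyl-1,3,2-dioxaborolane
Conditions: MeOCH2Cl, i-Pr2NEt, CH2Cl2, 0 °C → rt
Reagents that add atoms: chloromethyl methyl ether, COCCl
Why: MOM protection of a phenol; the pinacol boronate is untouched by the amine base.

Step 9
Reactants: 10 (Z)-1-{2-methoxy-5-(methoxymethoxy)-3-[(triisopropylsilyl)oxy]phenoxy}-2-(methoxymethoxy)ethenyl diphenyl phosphate; 12 2-[3-methoxy-4-(methoxymethoxy)phenyl]-4,4,5,5-tetramethyl-1,3,2-dioxaborolane
Product: 13 (E)-2-(methoxymethoxy)-1-[3-methoxy-4-(methoxymethoxy)phenyl]ethenyl 2-methoxy-5-(methoxymethoxy)-3-[(triisopropylsilyl)oxy]phenyl ether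
Conditions: Pd(PPh3)4 (5 mol %), Cs2CO3 (aq), DMF, 50 °C; chromatography on Et3N-treated silica
Reagents that add atoms: none
Why: Suzuki–Miyaura coupling of a ketene acetal phosphate with an arylboronate; oxidative addition into the C–OP bond and reductive elimination proceed with retention. Ring B therefore takes the place of the phosphate, cis to MOM-oxy, and the E enol ether should result.

Step 10
Reactants: 13 (E)-2-(methoxymethoxy)-1-[3-methoxy-4-(methoxymethoxy)phenyl]ethenyl 2-methoxy-5-(methoxymethoxy)-3-[(triisopropylsilyl)oxy]phenyl ether; 14 N,N-dimethylcarbamoyl chloride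
Product: 17 8-methoxy-3,5-bis(methoxymethoxy)-2-[3-methoxy-4-(methoxymethoxy)phenyl]-7-[(triisopropylsilyl)oxy]-4H-chromen-4-one, via aryllithium 15 (not isolated), via dimethylbenzamide 16 (not isolated)
Conditions: n-BuLi (1.1 equiv), THF, −78 → −20 °C; 14 (1.05 equiv), −78 → −20 °C; LiN(i-Pr)2 (2.5 equiv), −78 → 0 °C; aq NH4Cl
Reagents that add atoms: none
Why: Proposed new method: n-BuLi should remove the C4a proton, the only ring-A position flanked by two coordinating oxygens (the vinyloxy O1 and the 5-O-MOM group), while C6 is screened by the triisopropylsilyl ether and ring B offers only singly activated positions; the aryllithium 15 is then acylated by 14 to the tertiary benzamide 16 (C4–C4a). LiN(i-Pr)2 next removes the vinylic proton at C3, which is α to the MOM-oxy group, cis to O1 and held beside the amide carbonyl, and the vinyllithium adds to the amide in a 6-exo-trig anionic cyclisation (C3–C4) that closes ring C; the tetrahedral adduct loses dimethylamide on warming or work-up to give the 4-pyranone. The closest known reaction types are the directed remote metalation–cyclisation of 2-aryloxybenzamides to xanthones and the carbamoyl chloride quench of ortho-lithiated aryl ethers; the new element is that the remote carbanion is an α-alkoxyvinyl and not an aryl anion. No stereocentre is formed. The step needs site selectivity in the first lithiation, which the O1/5-O-MOM pair and the bulky silyl group should secure, and it needs the E geometry of 13, which places C3–Li on the side of O1 so that it can reach the amide and makes it the cis-β-oxygenated vinyllithium that resists β-elimination of aryloxide. Because a one-carbon unit is stitched between the two carbanion sites, a reversed order of metalation (C3 first, C4a second) would converge on the same product.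

Step 11
Reactants: 17 8-methoxy-3,5-bis(methoxymethoxy)-2-[3-methoxy-4-(methoxymethoxy)phenyl]-7-[(triisopropylsilyl)oxy]-4H-chromen-4-one
Product: 18 7-hydroxy-8-methoxy-3,5-bis(methoxymethoxy)-2-[3-methoxy-4-(methoxymethoxy)phenyl]-4H-chromen-4-one
Conditions: Bu4NF, THF, 0 °C; aq NH4Cl
Reagents that add atoms: none
Why: Fluoride-mediated cleavage of an aryl silyl ether; the MOM acetals and the pyranone are inert to fluoride at 0 °C.

Step 12
Reactants: 18 7-hydroxy-8-methoxy-3,5-bis(methoxymethoxy)-2-[3-methoxy-4-(methoxymethoxy)phenyl]-4H-chromen-4-one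
Product: 19 8-methoxy-3,5-bis(methoxymethoxy)-2-[3-methoxy-4-(methoxymethoxy)phenyl]-7-[(3-methylbut-2-en-1-yl)oxy]-4H-chromen-4-one
Conditions: prenyl bromide, K2CO3, acetone, rt → 40 °C
Reagents that add atoms: 1-bromo-3-methylbut-2-ene, CC(C)=CCBr
Why: Williamson ether synthesis (SN2) on the only free hydroxyl; weak base and low temperature should avoid C-alkylation and Claisen rearrangement.

Step 13
Reactants: 19 8-methoxy-3,5-bis(methoxymethoxy)-2-[3-methoxy-4-(methoxymethoxy)phenyl]-7-[(3-methylbut-2-en-1-yl)oxy]-4H-chromen-4-one
Product: 20 3,5-dihydroxy-2-(4-hydroxy-3-methoxyphenyl)-8-methoxy-7-[(3-methylbut-2-en-1-yl)oxy]-4H-chromen-4-one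
Conditions: HCl (1 M) in MeOH–THF, rt → 40 °C
Reagents that add atoms: none
Why: Acid-catalysed methanolysis of MOM acetals; the 3- and 5-O-MOM groups are activated by the neighbouring carbonyl, and the acidity is kept low so that the prenyl ether should not ionise.

## Compound list

1 | 2-methoxybenzene-1,3-diol | COc1c(O)cccc1O | starting material
2 | 2-methoxy-3-[(triisopropylsilyl)oxy]phenol | COc1c(O)cccc1O[Si](C(C)C)(C(C)C)C(C)C | intermediate
3 | methyl hydroxyacetate (methyl glycolate) | COC(=O)CO | starting material
4 | methyl (methoxymethoxy)acetate | COCOCC(=O)OC | intermediate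
5 | (methoxymethoxy)acetic acid | COCOCC(=O)O | intermediate
6 | 2-methoxy-3-[(triisopropylsilyl)oxy]phenyl (methoxymethoxy)acetate | COCOCC(=O)Oc1cccc(O[Si](C(C)C)(C(C)C)C(C)C)c1OC | intermediate
7 | 2-methoxy-5-(4,4,5,5-tetramethyl-1,3,2-dioxaborolan-2-yl)-3-[(triisopropylsilyl)oxy]phenyl (methoxymethoxy)acetate | COCOCC(=O)Oc1cc(B2OC(C)(C)C(C)(C)O2)cc(O[Si](C(C)C)(C(C)C)C(C)C)c1OC | intermediate (not isolated)
8 | 5-hydroxy-2-methoxy-3-[(triisopropylsilyl)oxy]phenyl (methoxymethoxy)acetate | COCOCC(=O)Oc1cc(O)cc(O[Si](C(C)C)(C(C)C)C(C)C)c1OC | intermediate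
9 | 2-methoxy-5-(methoxymethoxy)-3-[(triisopropylsilyl)oxy]phenyl (methoxymethoxy)acetate | COCOCC(=O)Oc1cc(OCOC)cc(O[Si](C(C)C)(C(C)C)C(C)C)c1OC | intermediate
10 | (Z)-1-{2-methoxy-5-(methoxymethoxy)-3-[(triisopropylsilyl)oxy]phenoxy}-2-(methoxymethoxy)ethenyl diphenyl phosphate | COCO/C=C(/Oc1cc(OCOC)cc(O[Si](C(C)C)(C(C)C)C(C)C)c1OC)OP(=O)(Oc1ccccc1)Oc1ccccc1 | intermediate
11 | 2-methoxy-4-(4,4,5,5-tetramethyl-1,3,2-dioxaborolan-2-yl)phenol | COc1cc(B2OC(C)(C)C(C)(C)O2)ccc1O | starting material
12 | 2-[3-methoxy-4-(methoxymethoxy)phenyl]-4,4,5,5-tetramethyl-1,3,2-dioxaborolane | COCOc1ccc(B2OC(C)(C)C(C)(C)O2)cc1OC | intermediate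
13 | (E)-2-(methoxymethoxy)-1-[3-methoxy-4-(methoxymethoxy)phenyl]ethenyl 2-methoxy-5-(methoxymethoxy)-3-[(triisopropylsilyl)oxy]phenyl ether | COCO/C=C(/Oc1cc(OCOC)cc(O[Si](C(C)C)(C(C)C)C(C)C)c1OC)c1ccc(OCOC)c(OC)c1 | intermediate
14 | N,N-dimethylcarbamoyl chloride | CN(C)C(=O)Cl | starting material
15 | {2-{[(E)-2-(methoxymethoxy)-1-[3-methoxy-4-(methoxymethoxy)phenyl]ethenyl]oxy}-3-methoxy-6-(methoxymethoxy)-4-[(triisopropylsilyl)oxy]phenyl}lithium | COCO/C=C(/Oc1c([Li])c(OCOC)cc(O[Si](C(C)C)(C(C)C)C(C)C)c1OC)c1ccc(OCOC)c(OC)c1 | intermediate (not isolated)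
16 | 2-{[(E)-2-(methoxymethoxy)-1-[3-methoxy-4-(methoxymethoxy)phenyl]ethenyl]oxy}-3-methoxy-6-(methoxymethoxy)-N,N-dimethyl-4-[(triisopropylsilyl)oxy]benzamide | COCO/C=C(/Oc1c(C(=O)N(C)C)c(OCOC)cc(O[Si](C(C)C)(C(C)C)C(C)C)c1OC)c1ccc(OCOC)c(OC)c1 | intermediate (not isolated)
17 | 8-methoxy-3,5-bis(methoxymethoxy)-2-[3-methoxy-4-(methoxymethoxy)phenyl]-7-[(triisopropylsilyl)oxy]-4H-chromen-4-one | COCOc1ccc(-c2oc3c(OC)c(O[Si](C(C)C)(C(C)C)C(C)C)cc(OCOC)c3c(=O)c2OCOC)cc1OC | intermediate
18 | 7-hydroxy-8-methoxy-3,5-bis(methoxymethoxy)-2-[3-methoxy-4-(methoxymethoxy)phenyl]-4H-chromen-4-one | COCOc1ccc(-c2oc3c(OC)c(O)cc(OCOC)c3c(=O)c2OCOC)cc1OC | intermediate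
19 | 8-methoxy-3,5-bis(methoxymethoxy)-2-[3-methoxy-4-(methoxymethoxy)phenyl]-7-[(3-methylbut-2-en-1-yl)oxy]-4H-chromen-4-one | COCOc1ccc(-c2oc3c(OC)c(OCC=C(C)C)cc(OCOC)c3c(=O)c2OCOC)cc1OC | intermediate
20 | 3,5-dihydroxy-2-(4-hydroxy-3-methoxyphenyl)-8-methoxy-7-[(3-methylbut-2-en-1-yl)oxy]-4H-chromen-4-one | COc1cc(-c2oc3c(OC)c(OCC=C(C)C)cc(O)c3c(=O)c2O)ccc1O | target

## Step count and risk

Total: 13 steps. Longest linear sequence: 11 steps (steps 2, 3, 4, 5, 6, 7, 9, 10, 11, 12, 13, from compound 3). The branch from compound 1 joins at step 4 and runs through 10 steps (steps 1, 4, 5, 6, 7, 9, 10, 11, 12, 13); the branch from compound 11 joins at step 9 and runs through 6 steps (steps 8, 9, 10, 11, 12, 13).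

**Step 10 (key step).**
- **What may go wrong:** The first lithiation may be diverted to the vinylic C3–H, to C6 or to ring B. LiN(i-Pr)2 may fail to metalate C3 of amide 16. The vinyllithium may undergo β-elimination of aryloxide. The released LiNMe2 may open the pyranone. Each of these follows from the absence of any precedent for a vinyl carbanion in this type of amide cyclisation.
- **Fallback (from 13, returning at 17):** Ring C is closed electrophilically instead of anionically, using two known reaction types. The aryllithium from 13 and n-BuLi is quenched with CO2 (directed ortho-metalation and carboxylation) to give 2-{[(E)-2-(methoxymethoxy)-1-[3-methoxy-4-(methoxymethoxy)phenyl]ethenyl]oxy}-3-methoxy-6-(methoxymethoxy)-4-[(triisopropylsilyl)oxy]benzoic acid F1. Neutral activation with 1-chloro-N,N,2-trimethylprop-1-en-1-amine at 0 °C gives 2-{[(E)-2-(methoxymethoxy)-1-[3-methoxy-4-(methoxymethoxy)phenyl]ethenyl]oxy}-3-methoxy-6-(methoxymethoxy)-4-[(triisopropylsilyl)oxy]benzoyl chloride F2. In the presence of 2,6-dimethylpyridine, F2 should C-acylate the enol ether at C3; the cation at C2 is stabilised by O1 and ring B, and loss of the C3 proton gives 17. This closure does not depend on vinyl anion formation or on the alkene geometry.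

**Step 7.**
- **What may go wrong:** The potassium enolate of the aryl ester may lose aryloxide (ketene formation) before it is phosphorylated, or the enolate geometry may be incompletely controlled.
- **Fallback (from 9, returning at 13):** The enol ether is built by C–O coupling and its geometry corrected photochemically. The acyl group of 9 is removed with pyrrolidine to give 2-methoxy-5-(methoxymethoxy)-3-[(triisopropylsilyl)oxy]phenol F3. Commercial 2-hydroxy-1-(4-hydroxy-3-methoxyphenyl)ethan-1-one is protected twice with MeOCH2Cl and i-Pr2NEt to give 2-(methoxymethoxy)-1-[3-methoxy-4-(methoxymethoxy)phenyl]ethan-1-one F4. Its chelated enolate (KN(SiMe3)2, N-phenylbis(trifluoromethanesulfonimide)) gives (Z)-2-(methoxymethoxy)-1-[3-methoxy-4-(methoxymethoxy)phenyl]ethenyl trifluoromethanesulfonate F5. Palladium-catalysed C–O coupling of F5 with F3 (Pd2(dba)3, dba = dibenzylideneacetone, 2-(di-tert-butylphosphino)biphenyl, K3PO4, toluene) should give, with retention, (Z)-2-(methoxymethoxy)-1-[3-methoxy-4-(methoxymethoxy)phenyl]ethenyl 2-methoxy-5-(methoxymethoxy)-3-[(triisopropylsilyl)oxy]phenyl ether F6. Triplet-sensitised isomerisation (Ir(ppy)3, ppy = 2-phenylpyridinato, blue light, MeCN) should enrich the less conjugated E isomer 13, in which ring B is twisted by the cis MOM-oxy group; remaining F6 is recycled.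

**Step 9.**
- **What may go wrong:** Aqueous base may hydrolyse the ketene acetal phosphate faster than the electron-rich boronate transmetalates, or the geometry may erode if the coupling is slow.
- **Fallback (from 10, returning at 13):** The polarity of the coupling is reversed and water and base are excluded. Compound 10 is stannylated (Me3SnSnMe3, Pd(PPh3)4, LiCl, THF) to [(Z)-1-{2-methoxy-5-(methoxymethoxy)-3-[(triisopropylsilyl)oxy]phenoxy}-2-(methoxymethoxy)ethenyl]trimethylstannane F7. F7 is joined in a Stille coupling (Pd(PPh3)4, CuI, CsF, DMF) with 4-iodo-2-methoxy-1-(methoxymethoxy)benzene F8, made from commercial 4-iodo-2-methoxyphenol and MeOCH2Cl. Both steps go with retention and should give 13.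

**Step 13.**
- **What may go wrong:** The prenyl ether may ionise, with cleavage or migration of the dimethylallyl group, before the slowest acetal (4′-O-MOM) has gone.
- **Fallback (from 18, returning at 20):** The acid step is moved ahead of the prenylation. Compound 18 is treated with HCl in MeOH to give 3,5,7-trihydroxy-2-(4-hydroxy-3-methoxyphenyl)-8-methoxy-4H-chromen-4-one F9. Ac2O in pyridine gives 2-[4-(acetyloxy)-3-methoxyphenyl]-8-methoxy-4-oxo-4H-chromene-3,5,7-triyl triacetate F10. Prenyl bromide with K2CO3 in acetone exchanges the most labile 7-acetate for prenyl, a known selectivity of peracetylated flavonoids, to give 2-[4-(acetyloxy)-3-methoxyphenyl]-8-methoxy-7-[(3-methylbut-2-en-1-yl)oxy]-4-oxo-4H-chromene-3,5-diyl diacetate F11. Mild methanolysis (K2CO3, MeOH, 0 °C) then gives 20 without exposing the prenyl ether to acid.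

## Further compounds

F1 | step 10 | 2-{[(E)-2-(methoxymethoxy)-1-[3-methoxy-4-(methoxymethoxy)phenyl]ethenyl]oxy}-3-methoxy-6-(methoxymethoxy)-4-[(triisopropylsilyl)oxy]benzoic acid | COCO/C=C(/Oc1c(C(=O)O)c(OCOC)cc(O[Si](C(C)C)(C(C)C)C(C)C)c1OC)c1ccc(OCOC)c(OC)c1
F2 | step 10 | 2-{[(E)-2-(methoxymethoxy)-1-[3-methoxy-4-(methoxymethoxy)phenyl]ethenyl]oxy}-3-methoxy-6-(methoxymethoxy)-4-[(triisopropylsilyl)oxy]benzoyl chloride | COCO/C=C(/Oc1c(C(=O)Cl)c(OCOC)cc(O[Si](C(C)C)(C(C)C)C(C)C)c1OC)c1ccc(OCOC)c(OC)c1
F3 | step 7 | 2-methoxy-5-(methoxymethoxy)-3-[(triisopropylsilyl)oxy]phenol | COCOc1cc(O)c(OC)c(O[Si](C(C)C)(C(C)C)C(C)C)c1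
F4 | step 7 | 2-(methoxymethoxy)-1-[3-methoxy-4-(methoxymethoxy)phenyl]ethan-1-one | COCOCC(=O)c1ccc(OCOC)c(OC)c1
F5 | step 7 | (Z)-2-(methoxymethoxy)-1-[3-methoxy-4-(methoxymethoxy)phenyl]ethenyl trifluoromethanesulfonate | COCO/C=C(\OS(=O)(=O)C(F)(F)F)c1ccc(OCOC)c(OC)c1
F6 | step 7 | (Z)-2-(methoxymethoxy)-1-[3-methoxy-4-(methoxymethoxy)phenyl]ethenyl 2-methoxy-5-(methoxymethoxy)-3-[(triisopropylsilyl)oxy]phenyl ether | COCO/C=C(\Oc1cc(OCOC)cc(O[Si](C(C)C)(C(C)C)C(C)C)c1OC)c1ccc(OCOC)c(OC)c1
F7 | step 9 | [(Z)-1-{2-methoxy-5-(methoxymethoxy)-3-[(triisopropylsilyl)oxy]phenoxy}-2-(methoxymethoxy)ethenyl]trimethylstannane | COCO/C=C(/Oc1cc(OCOC)cc(O[Si](C(C)C)(C(C)C)C(C)C)c1OC)[Sn](C)(C)C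
F8 | step 9 | 4-iodo-2-methoxy-1-(methoxymethoxy)benzene | COCOc1ccc(I)cc1OC
F9 | step 13 | 3,5,7-trihydroxy-2-(4-hydroxy-3-methoxyphenyl)-8-methoxy-4H-chromen-4-one | COc1cc(-c2oc3c(OC)c(O)cc(O)c3c(=O)c2O)ccc1O
F10 | step 13 | 2-[4-(acetyloxy)-3-methoxyphenyl]-8-methoxy-4-oxo-4H-chromene-3,5,7-triyl triacetate | COc1cc(-c2oc3c(OC)c(OC(C)=O)cc(OC(C)=O)c3c(=O)c2OC(C)=O)ccc1OC(C)=O
F11 | step 13 | 2-[4-(acetyloxy)-3-methoxyphenyl]-8-methoxy-7-[(3-methylbut-2-en-1-yl)oxy]-4-oxo-4H-chromene-3,5-diyl diacetate | COc1cc(-c2oc3c(OC)c(OCC=C(C)C)cc(OC(C)=O)c3c(=O)c2OC(C)=O)ccc1OC(C)=O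
A1 | alternative 1 | methyl 4-acetyl-6-hydroxy-3-methoxy-2-(pivaloyloxy)benzoate | COC(=O)c1c(O)cc(C(C)=O)c(OC)c1OC(=O)C(C)(C)C
A2 | alternative 2 | 8-methoxy-3,5-bis(methoxymethoxy)-2-[3-methoxy-4-(methoxymethoxy)phenyl]-7-[(3-methylbut-2-en-1-yl)oxy]-4H-chromen-4-one | COCOc1ccc(-c2oc3c(OC)c(OCC=C(C)C)cc(OCOC)c3c(=O)c2OCOC)cc1OC
A3 | alternative 3 | methyl 6-(benzyloxy)-2,4-dihydroxy-3-methoxybenzoate | COC(=O)c1c(O)c(OC)c(O)cc1OCc1ccccc1
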